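**Retrosynthetic overview**
1. Feature: in ring B the bromine-bearing carbon C2' is bonded directly to the ether carbon C1'. This C(OAr)–C(Br) pair is what remains when one CBr carbon is slipped between the two olefinic carbons of a cyclopentenyl aryl ether.
2. Last disconnection: the C3–Br, C4–Br and C5–Br bonds of ring A and the C4'–Br bond of ring B are removed (fourfold SEAr on the free phenol), and the phenol is then masked as its MOM ether.
3. Key disconnection: aromatic ring B ⇒ 2-aryloxy-3-bromocyclohexa-1,3-diene ⇒ cyclopentenyl aryl ether + CBr2 from bromoform (C1'–C2' and C2'–C3' are cut).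
4. Enol ether C1'–O bond ⇒ 3-methoxy-2-(methoxymethoxy)phenol + 1-bromocyclopentene. The phenol ⇒ o-vanillin (MOM protection, Baeyer–Villiger oxidation).
5. Ring order: ring A and the five-membered ring are bought. A cyclopropane is closed and opened in step 4, which creates six-membered ring B, and step 5 makes it aromatic.

Key step: step 4

Remark: the target is achiral. The only stereocentres of the route are those of transient 8 (racemic, cis-fused by ring strain), and they vanish within the same step. Primed locants refer to ring B (C1' bears the ether oxygen). Unprimed locants refer to ring A numbered as the phenol (C1 = C–OH, C2 = C–OAr, C6 = C–OMe).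

Step 1
Reactants: 1 o-vanillin (2-hydroxy-3-methoxybenzaldehyde)
Product: 2 3-methoxy-2-(methoxymethoxy)benzaldehyde
Conditions: NaH (1.1 equiv), MOMCl (1.2 equiv), DMF, 0 °C → rt
Reagents that add atoms: chloromethyl methyl ether (MOMCl), COCCl
Why: Williamson-type O-alkylation of the sodium phenoxide by the highly reactive α-chloro ether, in which the aldehyde is untouched and the acetal formed tolerates the basic and oxidative steps up to step 6.

Step 2
Reactants: 2 3-methoxy-2-(methoxymethoxy)benzaldehyde
Product: 4 3-methoxy-2-(methoxymethoxy)phenol, via aryl formate 3 (not isolated)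
Conditions: mCPBA (1.3 equiv), CH2Cl2, 0 °C → rt; aq NaHCO3 wash, concentrate; then K2CO3 (0.2 equiv), MeOH, rt
Reagents that add atoms: meta-chloroperoxybenzoic acid (mCPBA), O=C(OO)c1cccc(Cl)c1
Why: Baeyer–Villiger (Dakin-type) oxidation, in which the electron-rich 2,3-dialkoxyaryl group of the Criegee adduct migrates in preference to hydride and formate 3 is transesterified by methanol under conditions that leave the MOM acetal intact.

Step 3
Reactants: 4 3-methoxy-2-(methoxymethoxy)phenol; 5 1-bromocyclopentene
Product: 6 1-(cyclopent-1-en-1-yloxy)-3-methoxy-2-(methoxymethoxy)benzene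
Conditions: CuI (10 mol%), N,N-dimethylglycine hydrochloride (30 mol%), Cs2CO3 (2.5 equiv), 5 (1.5 equiv), dioxane, sealed tube, 100 °C; chromatography on Et3N-deactivated silica
Reagents that add atoms: none
Why: Ullmann-type C–O coupling of a phenol with a vinyl bromide under monovalent-copper/amino acid catalysis, which replaces the sp2 C–Br bond without moving the double bond and is helped by the small five-membered partner and by the single ortho substituent next to the phenoxide oxygen.

Step 4
Reactants: 6 1-(cyclopent-1-en-1-yloxy)-3-methoxy-2-(methoxymethoxy)benzene; 7 bromoform
Product: 9 1-[(6-bromocyclohexa-1,5-dien-1-yl)oxy]-3-methoxy-2-(methoxymethoxy)benzene, via dibromocyclopropane 8 (not isolated)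
Conditions: KOtBu (3.5 equiv), 7 (1.3 equiv, slow addition), dry hexane/toluene, −30 → −10 °C; then warm to 50 °C; non-acidic work-up
Reagents that add atoms: none
Why: KOtBu removes HBr from 7 by α-elimination, and the singlet, electrophilic CBr2 adds in one concerted cheletropic [2+1] step across the enol ether double bond of 6, making the C1'–C2' and C2'–C3' bonds and bringing in the C2'–Br bond (cyclopropane 8). On warming, 8 undergoes the disrotatory two-electron cyclopropyl-to-allyl opening (Woodward–Hoffmann–DePuy rule): the endo bromide leaves while the shared C1'–C3' bond breaks, pushed by the aryloxy lone pair, and the resulting 1-aryloxy-2-bromocyclohexenyl cation gives up its C6' proton, next to the oxocarbenium carbon, to KOtBu to give 9. The closest known reaction type is the dihalocarbene ring enlargement of cyclopentanone alkyl and silyl enol ethers to 2-halocyclohexenones or halocyclohexadienes, and of indene to 2-halonaphthalene. Ring B is thus closed not by cyclisation but by one-carbon ring enlargement, a three-membered ring being closed by [2+1] addition and the bond it shares with the five-membered ring then being cut. The two stereocentres of 8 (C1' and C3', cis by ring strain, racemic) are erased in the opening, so no stereocontrol is needed. The step needs chemoselectivity for the enol ether alkene over ring A and the acetal C–H bonds, which its far higher nucleophilicity secures, and it needs 9 to be kept from further carbene and from solvolysis, which is secured by consuming 7 below −10 °C before 8 opens and by a dry hydrocarbon medium with surplus KOtBu that binds tBuOH and HBr; proton loss from C4' instead of C6' would only shift the diene and leads to the same arene in step 5.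

Step 5
Reactants: 9 1-[(6-bromocyclohexa-1,5-dien-1-yl)oxy]-3-methoxy-2-(methoxymethoxy)benzene
Product: 10 1-(2-bromophenoxy)-3-methoxy-2-(methoxymethoxy)benzene
Conditions: DDQ (1.2 equiv), dry toluene, rt → 60 °C; filter, wash with aq NaHCO3
Reagents that add atoms: none
Why: Dehydrogenative aromatisation with DDQ, in which hydride is taken from the allylic C5' methylene to give a cyclohexadienyl cation stabilised by the C1' oxygen, loss of the C4' proton gives the arene, and the C–Br bond, the MOM acetal and the methyl ether are inert in dry toluene.

Step 6
Reactants: 10 1-(2-bromophenoxy)-3-methoxy-2-(methoxymethoxy)benzene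
Product: 11 2-(2-bromophenoxy)-6-methoxyphenol
Conditions: HCl (cat.), MeOH, 50 °C
Reagents that add atoms: none
Why: Acid-catalysed acetal exchange, in which methanol as solvent captures the methoxymethyl cation before it can alkylate the electron-rich ring A, while the diaryl ether, the aryl methyl ether and the aryl bromide do not react.

Step 7
Reactants: 11 2-(2-bromophenoxy)-6-methoxyphenol
Product: 12 3,4,5-tribromo-2-(2,4-dibromophenoxy)-6-methoxyphenol (target)
Conditions: Br2 (4.3 equiv), AcOH, rt → 50 °C; aq NaHSO3 quench
Reagents that add atoms: bromine, BrBr
Why: Fourfold electrophilic aromatic bromination, in which every free position of ring A lies para to an oxygen donor (C4 to OH, C3 to OMe, C5 to OAr) and is filled, the ether oxygen directs ring B to its para carbon C4', and the hindered C6' of the then doubly brominated ring B should not react without a Lewis acid.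

**Compound list**
1 | o-vanillin (2-hydroxy-3-methoxybenzaldehyde) | COc1cccc(C=O)c1O | starting material
2 | 3-methoxy-2-(methoxymethoxy)benzaldehyde | COCOc1c(OC)cccc1C=O | intermediate
3 | 3-methoxy-2-(methoxymethoxy)phenyl formate (not isolated) | COCOc1c(OC)cccc1OC=O | intermediate
4 | 3-methoxy-2-(methoxymethoxy)phenol | COCOc1c(OC)cccc1O | intermediate
5 | 1-bromocyclopentene | BrC1=CCCC1 | starting material
6 | 1-(cyclopent-1-en-1-yloxy)-3-methoxy-2-(methoxymethoxy)benzene | COCOc1c(OC)cccc1OC1=CCCC1 | intermediate
7 | bromoform | BrC(Br)Br | starting material
8 | 1-[(6,6-dibromobicyclo[3.1.0]hexan-1-yl)oxy]-3-methoxy-2-(methoxymethoxy)benzene (racemic, cis ring fusion, one enantiomer drawn; not isolated) | COCOc1c(OC)cccc1O[C@@]12CCC[C@@H]1C2(Br)Br | intermediate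
9 | 1-[(6-bromocyclohexa-1,5-dien-1-yl)oxy]-3-methoxy-2-(methoxymethoxy)benzene | COCOc1c(OC)cccc1OC1=CCCC=C1Br | intermediate
10 | 1-(2-bromophenoxy)-3-methoxy-2-(methoxymethoxy)benzene | COCOc1c(OC)cccc1Oc1ccccc1Br | intermediate
11 | 2-(2-bromophenoxy)-6-methoxyphenol | COc1cccc(Oc2ccccc2Br)c1O | intermediate
12 | 3,4,5-tribromo-2-(2,4-dibromophenoxy)-6-methoxyphenol | COc1c(O)c(Oc2ccc(Br)cc2Br)c(Br)c(Br)c1Br | target

Total step count: 7. Longest linear sequence: 7 (from o-vanillin 1).

**Steps most likely to fail**

1. Step 4 (key step).
   - Risk: an aryl enol ether is less nucleophilic than an alkyl one, so cyclopropanation may lag behind decay of the carbene. The ring-opened cation may be intercepted by tert-butoxide or by traces of water, with expulsion of the aryloxide. The diene may take up a second carbene if the cyclopropane opens too early.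
   - Fallback (ring B is bought as an arene instead of being built): the fallback sets out from 4. An Ullmann diaryl ether coupling with commercial 1-bromo-2-iodobenzene (Brc1ccccc1I; CuI, picolinic acid, K3PO4, DMSO, 90 °C) is used. The C–I bond reacts much faster than the C–Br bond, so the coupling should deliver 10 directly. Steps 3 to 5 are bypassed and the route is rejoined at 10. No compound outside the list is made (F0).

2. Step 3.
   - Risk: activation of the trisubstituted vinyl bromide by copper may be sluggish, volatile 5 may be lost at the reaction temperature, and the enol ether may hydrolyse during purification.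
   - Fallback (palladium and a vinyl sulfonate instead of copper and a vinyl halide): cyclopentanone is converted with Tf2O and 2,6-di-tert-butyl-4-methylpyridine in CH2Cl2 into cyclopent-1-en-1-yl trifluoromethanesulfonate F1. This is coupled with 4 under zerovalent-palladium catalysis (Pd2(dba)3, 2-(di-tert-butylphosphino)biphenyl, NaOtBu, toluene, 100 °C). This Buchwald–Hartwig-type C–O coupling is established for cyclic enol triflates and phenols. The fallback sets out from 4 and returns at 6.

3. Step 7.
   - Risk: bromination at C4' may remain incomplete once ring A has become electron-poor and withdraws the ether lone pair. Forcing conditions may bring over-bromination at C6' or oxidative dearomatisation of the free phenol.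
   - Fallback (staged bromination with the phenol masked): the fallback sets out from 11.
     - Br2 (3 equiv) in CH2Cl2/AcOH at 0 °C should fill ring A only and give 3,4,5-tribromo-2-(2-bromophenoxy)-6-methoxyphenol F2.
     - Ac2O/pyridine converts it into 3,4,5-tribromo-2-(2-bromophenoxy)-6-methoxyphenyl acetate F3, in which ring A is fully substituted and protected against oxidation.
     - Br2 (1.1 equiv) with FeBr3 (5 mol%) in CH2Cl2 then brominates the only activated open position, C4', to give 3,4,5-tribromo-2-(2,4-dibromophenoxy)-6-methoxyphenyl acetate F4.
     - K2CO3 in MeOH removes the acetate, and the route is rejoined at 12.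

**Further compounds**
F0 | step 4 | none | none
F1 | step 3 | cyclopent-1-en-1-yl trifluoromethanesulfonate | O=S(=O)(OC1=CCCC1)C(F)(F)F
F2 | step 7 | 3,4,5-tribromo-2-(2-bromophenoxy)-6-methoxyphenol | COc1c(O)c(Oc2ccccc2Br)c(Br)c(Br)c1Br
F3 | step 7 | 3,4,5-tribromo-2-(2-bromophenoxy)-6-methoxyphenyl acetate | COc1c(OC(C)=O)c(Oc2ccccc2Br)c(Br)c(Br)c1Br
F4 | step 7 | 3,4,5-tribromo-2-(2,4-dibromophenoxy)-6-methoxyphenyl acetate | COc1c(OC(C)=O)c(Oc2ccc(Br)cc2Br)c(Br)c(Br)c1Br
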